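The easy mistake with this flask is to read 1 mol% of initiator as chains of 100 units, as if each initiator began a chain and the free monomer joined them evenly. That even case is a good zero for the scale, once the count is corrected.

in all of them: free monomer 0.11 M; initiator 1 mol%; impurity 0.36 mM
- north-west: the very flask that is asked about, followed so far
- flask: time 20 h

north-west run (percent of the free monomer charged)

| time / h | monomer in chains / % | free monomer / % |
|---|---|---|
| 0.200 | 2.6 | 97.7 |
| 0.667 | 12.8 | 87.4 |
| 1.00 | 19.9 | 79.9 |
| 1.50 | 28.9 | 71.2 |
| 2.50 | 40.6 | 58.7 |
| 3.00 | 44.8 | 54.9 |
| 4.00 | 51.5 | 48.3 |

(each reading ± 0.5 percentage points)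

- the average divides the monomer in chains by the number of chains begun, living and dead together
- the numbers in the tables scatter with a standard deviation of 0.5 percentage points
- on the list of suspects stand: free monomer + initiator -> living end + monomer in chains; initiator + impurity -> spent initiator A; free monomer + living end -> monomer in chains + living end; 2 initiator -> spent initiator B; monomer in chains + living end -> free monomer + living end; living end -> dead end C
- the earlier runs do not show the number of chains; that part of a forecast is a guess

* whether the average number of monomer units in a chain (chains begun, living or dead) reaches 500 by 20 h (yes / no)
* average number of monomer units in a chain (chains begun, living or dead) at 20 h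

How many initiators can begin a chain? The impurity stands at about a third of the 1.10 mM initiator. If it is the limiting reagent of that side step and takes one initiator each, 0.740 mM remain. We call the free monomer charged per remaining initiator the even share, S: here 149 units.

Can S reach the length wanted? No: 500 stands 3.36 times higher, and would take 0.220 mM of chains.

How much of S gets used? Monomer in chains reads 51.5 % at 4.00 h and is slowing. We therefore commit to a length between 76.7 and 149, so the answer is no.

The forecast says no with a length of 97, inside our range, and of its chains it says “perhaps less with initiator coupling”.

The flask gives no, with a length of 124.

    free monomer + initiator → living end + monomer in chains (k = 0.00740 L mol⁻¹ s⁻¹)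
    initiator + impurity → spent initiator A (k = 96.0 L mol⁻¹ s⁻¹)
    free monomer + living end → monomer in chains + living end, rate k3*[living end]*[free monomer] (k = 0.190 L mol⁻¹ s⁻¹)
    2 initiator → spent initiator B (k = 0.400 L mol⁻¹ s⁻¹)
    monomer in chains + living end → free monomer + living end, rate k5*[living end] as long as [monomer in chains] is above zero (k = 0.00150 s⁻¹)
    living end → dead end C (k = 9.50 × 10⁻⁵ s⁻¹)

With 62.2 % in chains, S gives 92.7, and the flask stands 1.34 times higher, holding 5.51 × 10⁻⁴ M of dead ends. Taking two initiators for each spent initiator B from 0.740 mM leaves 0.552 mM. In the neighbour with 0.044 M of free monomer, S is 550; its 10.9 % in chains gives 60.0, against a simulated 68.3. The flask has come to rest: at 20.0 h living ends are 0.120 % of dead ends and free monomer stands at 37.8 %, and ten times as long, at 200 h, free monomer stands at 37.8 %, while the length at 200 h is 124.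

(All runs were computed with made-up constants; noise was put on by code.)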